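**Retrosynthetic overview**
1. Vitrofolal B comes from its 3,6-bis(isopropyl ether). The CHO group comes from the CO2Me group of methyl 4-aryl-3-hydroxy-5-methoxy-6-isopropoxy-2-naphthoate.
2. Ring B of that naphthoate is cut at C4–C4a (intramolecular Pd ketone α-arylation of an aryl bromide) and at C1=C2 (intermolecular Knoevenagel/aldol condensation, the bond that joins the two fragments).
3. Fragment 1 (ring A plus C1) is 2-bromo-O-isopropylvanillin, made from vanillin by directed ortho-lithiation. Fragment 2 (ring C plus C2, C3, C4 and the ester carbon) is methyl 4-(3,4-dimethoxyphenyl)-3-oxobutanoate, made from homoveratric acid and Meldrum's acid.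
4. Ring order: benzene rings A and C are bought. Ring B is the only ring made, with C1=C2 formed first and C4–C4a second, and it aromatises on closure.

Assumption: the SMILES has no stereodescriptor and the molecule has no stereocentre. The biaryl axis is not configurationally stable, because both ortho positions of the dimethoxyphenyl ring carry H. The compound is therefore treated as achiral and no stereocontrol is needed.

Naphthalene locants used below: C2 = CO2Me/CHO, C3 = OH, C4 = aryl, C5 = OMe, C6 = OH.

Step 1
Reactants: 1 vanillin (4-hydroxy-3-methoxybenzaldehyde)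
Product: 2 3-methoxy-4-(propan-2-yloxy)benzaldehyde
Conditions: 2-bromopropane (1.5 equiv), K2CO3 (2 equiv), DMF, 70 °C
Reagents that add atoms: 2-bromopropane, CC(C)Br
Why: Williamson ether synthesis (SN2 O-alkylation of the acidic para-formyl phenoxide) installs an ether that survives n-BuLi, carbonate bases, palladium and hydride, is a poor lithiation director, and can later be cleaved beside methyl ethers; no stereocentre is formed.

Step 2
Reactants: 2 3-methoxy-4-(propan-2-yloxy)benzaldehyde
Product: 3 4-(dimethoxymethyl)-2-methoxy-1-(propan-2-yloxy)benzene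
Conditions: HC(OMe)3 (1.5 equiv), p-TsOH (1 mol %), MeOH, reflux; Et3N quench
Reagents that add atoms: trimethyl orthoformate, COC(OC)OC
Why: Acid-catalysed acetalisation, driven to completion by the orthoester as water scavenger, masks the aldehyde against n-BuLi and turns it into a lithium-coordinating directing group; no stereocentre is formed.

Step 3
Reactants: 3 4-(dimethoxymethyl)-2-methoxy-1-(propan-2-yloxy)benzene
Product: 6 2-bromo-3-methoxy-4-(propan-2-yloxy)benzaldehyde, via aryllithium 4 (not isolated), via bromo acetal 5 (not isolated)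
Conditions: n-BuLi (1.3 equiv), Et2O, 0 °C to rt, 3 h; BrCH2CH2Br (1.5 equiv), −78 °C to rt; then 2 M HCl, THF, rt
Reagents that add atoms: 1,2-dibromoethane, BrCCBr; water, O
Why: Directed ortho-metalation, in which the acetal and the methoxy group stand 1,3 to each other and together steer n-BuLi to the C–H between them (the bulky isopropoxy group directs poorly), after which the aryllithium takes bromine from 1,2-dibromoethane with loss of ethene and aqueous acid hydrolyses the acetal; no stereocentre is formed.

Step 4
Reactants: 7 (3,4-dimethoxyphenyl)acetic acid (homoveratric acid); 8 Meldrum's acid (2,2-dimethyl-1,3-dioxane-4,6-dione)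
Product: 9 5-[2-(3,4-dimethoxyphenyl)-1-hydroxyethylidene]-2,2-dimethyl-1,3-dioxane-4,6-dione
Conditions: DCC (1.1 equiv), DMAP (1.2 equiv), CH2Cl2, 0 °C to rt; filter, wash with aq. KHSO4
Reagents that add atoms: none
Why: Carbodiimide-mediated C-acylation of Meldrum's acid (first half of the Oikawa–Yonemitsu β-keto ester synthesis, a Claisen-type acylation) works because DMAP passes the activated acyl group to the very acidic C5 of 8 and the product is held as its stable enol; no stereocentre is formed.

Step 5
Reactants: 9 5-[2-(3,4-dimethoxyphenyl)-1-hydroxyethylidene]-2,2-dimethyl-1,3-dioxane-4,6-dione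
Product: 11 methyl 4-(3,4-dimethoxyphenyl)-3-oxobutanoate, via acylketene 10 (not isolated)
Conditions: MeOH, reflux, 4 h
Reagents that add atoms: methanol, CO
Why: Thermal cycloreversion of the acyl Meldrum's acid (second half of the Oikawa–Yonemitsu synthesis) expels acetone and CO2 to give an acylketene that methanol traps cleanly as the β-keto ester; no stereocentre is formed.

Step 6 (key fragment union)
Reactants: 6 2-bromo-3-methoxy-4-(propan-2-yloxy)benzaldehyde; 11 methyl 4-(3,4-dimethoxyphenyl)-3-oxobutanoate
Product: 12 methyl 2-{[2-bromo-3-methoxy-4-(propan-2-yloxy)phenyl]methylidene}-4-(3,4-dimethoxyphenyl)-3-oxobutanoate (E/Z mixture)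
Conditions: piperidine (0.2 equiv), AcOH (0.2 equiv), toluene, Dean–Stark, reflux
Reagents that add atoms: none
Why: Intermolecular Knoevenagel condensation (aldol-type addition and dehydration), in which only the doubly activated C2 methylene of 11 is enolised by piperidinium acetate, adds to the aldehyde of 6 and loses water irreversibly, forms the future C1=C2 bond with complete regiocontrol; no stereocentre is formed and the E/Z ratio does not matter because both isomers converge in step 7.

Step 7
Reactants: 12 methyl 2-{[2-bromo-3-methoxy-4-(propan-2-yloxy)phenyl]methylidene}-4-(3,4-dimethoxyphenyl)-3-oxobutanoate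
Product: 14 methyl 4-(3,4-dimethoxyphenyl)-3-hydroxy-5-methoxy-6-(propan-2-yloxy)naphthalene-2-carboxylate, via keto tautomer 13 (not isolated)
Conditions: Pd(OAc)2 (5 mol %), PPh3 (20 mol %), Cs2CO3 (2.5 equiv), degassed DMF, 100 °C; then 1 M HCl
Reagents that add atoms: none
Why: Intramolecular Buchwald–Hartwig–Miura ketone α-arylation, in which Cs2CO3 enolises the only acidic site left (the benzylic CH2 next to the ketone), zerovalent palladium made in situ inserts into the C–Br bond activated by the ortho acceptor-substituted vinyl group, free PPh3 and base interconvert the alkene isomers by reversible conjugate addition so that material drains through the E isomer (ketone cis to ring A), and reductive elimination closes the six-membered ring; the transient racemic stereocentre of 13 is erased by irreversible tautomerisation to the naphthol.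

Step 8
Reactants: 14 methyl 4-(3,4-dimethoxyphenyl)-3-hydroxy-5-methoxy-6-(propan-2-yloxy)naphthalene-2-carboxylate
Product: 15 methyl 4-(3,4-dimethoxyphenyl)-5-methoxy-3,6-di(propan-2-yloxy)naphthalene-2-carboxylate
Conditions: 2-bromopropane (3 equiv), Cs2CO3 (2 equiv), DMF, 60 °C
Reagents that add atoms: 2-bromopropane, CC(C)Br
Why: Williamson ether synthesis on the cesium naphtholate masks the only free OH so that the reduction and oxidation that follow run on a neutral substrate with no o-quinone methide or phenol oxidation pathway, and the new ether falls off together with the C6 ether in the last step; no stereocentre is formed.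

Step 9
Reactants: 15 methyl 4-(3,4-dimethoxyphenyl)-5-methoxy-3,6-di(propan-2-yloxy)naphthalene-2-carboxylate
Product: 16 [4-(3,4-dimethoxyphenyl)-5-methoxy-3,6-di(propan-2-yloxy)naphthalen-2-yl]methanol
Conditions: LiAlH4 (1.5 equiv), THF, 0 °C to rt; Fieser work-up
Reagents that add atoms: none
Why: Hydride reduction of the aryl ester to the primary benzylic alcohol is clean because aryl alkyl ethers are the only other functional groups and are inert to LiAlH4; no stereocentre is formed.

Step 10
Reactants: 16 [4-(3,4-dimethoxyphenyl)-5-methoxy-3,6-di(propan-2-yloxy)naphthalen-2-yl]methanol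
Product: 17 4-(3,4-dimethoxyphenyl)-5-methoxy-3,6-di(propan-2-yloxy)naphthalene-2-carbaldehyde
Conditions: activated MnO2 (15 equiv), CH2Cl2, rt
Reagents that add atoms: none
Why: Chemoselective MnO2 oxidation of an electron-rich benzylic alcohol stops at the aldehyde and leaves the ethers untouched; no stereocentre is formed.

Step 11
Reactants: 17 4-(3,4-dimethoxyphenyl)-5-methoxy-3,6-di(propan-2-yloxy)naphthalene-2-carbaldehyde
Product: 18 vitrofolal B (4-(3,4-dimethoxyphenyl)-3,6-dihydroxy-5-methoxynaphthalene-2-carbaldehyde)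
Conditions: BCl3 (1 M in CH2Cl2, 5 equiv), CH2Cl2, −78 °C to 0 °C; then H2O
Reagents that add atoms: none
Why: Lewis-acid ether cleavage discriminates by alkyl group, since the secondary isopropyl ethers ionise far faster than methyl ethers (the C3 ether is further helped by chelation of boron to the neighbouring aldehyde), so both naphthols are freed while the three methoxy groups and the aldehyde survive; the product has no stereocentre.

**Compound list**
1 | vanillin (4-hydroxy-3-methoxybenzaldehyde) | COc1cc(C=O)ccc1O | starting material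
2 | 3-methoxy-4-(propan-2-yloxy)benzaldehyde | COc1cc(C=O)ccc1OC(C)C | intermediate
3 | 4-(dimethoxymethyl)-2-methoxy-1-(propan-2-yloxy)benzene | COC(OC)c1ccc(OC(C)C)c(OC)c1 | intermediate
4 | [6-(dimethoxymethyl)-2-methoxy-3-(propan-2-yloxy)phenyl]lithium (aryllithium, not isolated) | [Li]c1c(C(OC)OC)ccc(OC(C)C)c1OC | intermediate
5 | 2-bromo-1-(dimethoxymethyl)-3-methoxy-4-(propan-2-yloxy)benzene (bromo acetal, not isolated) | COC(OC)c1ccc(OC(C)C)c(OC)c1Br | intermediate
6 | 2-bromo-3-methoxy-4-(propan-2-yloxy)benzaldehyde | O=Cc1ccc(OC(C)C)c(OC)c1Br | intermediate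
7 | (3,4-dimethoxyphenyl)acetic acid | COc1ccc(CC(=O)O)cc1OC | starting material
8 | Meldrum's acid (2,2-dimethyl-1,3-dioxane-4,6-dione) | CC1(C)OC(=O)CC(=O)O1 | starting material
9 | 5-[2-(3,4-dimethoxyphenyl)-1-hydroxyethylidene]-2,2-dimethyl-1,3-dioxane-4,6-dione | COc1ccc(CC(O)=C2C(=O)OC(C)(C)OC2=O)cc1OC | intermediate
10 | 4-(3,4-dimethoxyphenyl)but-1-ene-1,3-dione (acylketene, not isolated) | COc1ccc(CC(=O)C=C=O)cc1OC | intermediate
11 | methyl 4-(3,4-dimethoxyphenyl)-3-oxobutanoate | COC(=O)CC(=O)Cc1ccc(OC)c(OC)c1 | intermediate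
12 | methyl 2-{[2-bromo-3-methoxy-4-(propan-2-yloxy)phenyl]methylidene}-4-(3,4-dimethoxyphenyl)-3-oxobutanoate (E/Z mixture, so no alkene descriptor) | COC(=O)C(=Cc1ccc(OC(C)C)c(OC)c1Br)C(=O)Cc1ccc(OC)c(OC)c1 | intermediate
13 | methyl 4-(3,4-dimethoxyphenyl)-5-methoxy-3-oxo-6-(propan-2-yloxy)-3,4-dihydronaphthalene-2-carboxylate (keto tautomer, racemic, not isolated) | COC(=O)C1=Cc2ccc(OC(C)C)c(OC)c2C(c2ccc(OC)c(OC)c2)C1=O | intermediate
14 | methyl 4-(3,4-dimethoxyphenyl)-3-hydroxy-5-methoxy-6-(propan-2-yloxy)naphthalene-2-carboxylate | COC(=O)c1cc2ccc(OC(C)C)c(OC)c2c(-c2ccc(OC)c(OC)c2)c1O | intermediate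
15 | methyl 4-(3,4-dimethoxyphenyl)-5-methoxy-3,6-di(propan-2-yloxy)naphthalene-2-carboxylate | COC(=O)c1cc2ccc(OC(C)C)c(OC)c2c(-c2ccc(OC)c(OC)c2)c1OC(C)C | intermediate
16 | [4-(3,4-dimethoxyphenyl)-5-methoxy-3,6-di(propan-2-yloxy)naphthalen-2-yl]methanol | OCc1cc2ccc(OC(C)C)c(OC)c2c(-c2ccc(OC)c(OC)c2)c1OC(C)C | intermediate
17 | 4-(3,4-dimethoxyphenyl)-5-methoxy-3,6-di(propan-2-yloxy)naphthalene-2-carbaldehyde | O=Cc1cc2ccc(OC(C)C)c(OC)c2c(-c2ccc(OC)c(OC)c2)c1OC(C)C | intermediate
18 | vitrofolal B | COc1ccc(-c2c(O)c(C=O)cc3ccc(O)c(OC)c23)cc1OC | target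

**Step count**
Total steps: 11. Longest linear sequence: 9 (steps 1–3 and 6–11). Steps 4–5 form a two-step side branch.

**Three steps most likely to fail**

Risk A, the directed lithiation and bromination (step 3). Lithiation may be incomplete or may leak to the positions ortho to the isopropoxy group or on the far side of the acetal. The fallback sets out from 1 and comes back at 6, and it replaces lithiation by electrophilic nitration and a Sandmeyer reaction.
- Acetylation (Ac2O, pyridine) gives vanillin acetate F1.
- Fuming HNO3 at −10 °C gives the 2-nitro acetate F2. The weakly donating acetoxy group leaves the methoxy group in control, and it directs to the position between itself and the formyl group.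
- Aqueous NaOH followed by HCl gives 2-nitrovanillin F3.
- 2-Bromopropane and K2CO3 in DMF give the nitro isopropyl ether F4.
- Fe powder in AcOH/EtOH gives the amino aldehyde F5.
- NaNO2 in aqueous HBr at 0 °C gives the diazonium bromide F6.
- CuBr converts F6 into 6.

Risk B, the palladium ring closure (step 7). Compound 12 is a strong Michael acceptor, only its E isomer can close, and the C–Br bond is flanked on both sides. The fallback sets out from 12 and comes back at 14. It performs the arylation on a plain saturated benzyl ketone and restores the ester and the aromaticity afterwards.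
- Hantzsch ester in EtOH at 60 °C reduces the alkene to the saturated keto ester F7.
- Krapcho demethoxycarbonylation (LiCl, wet DMSO, 140 °C) gives the benzyl ketone F8. Its only ring-forming enolate carbon is the benzylic one.
- Pd2(dba)3, Xantphos and K3PO4 in toluene at 100 °C, under strict exclusion of air, give the 1-aryl-2-tetralone F9.
- NaH and dimethyl carbonate in refluxing THF give the tetralone ester F10. Acylation at the aryl-bearing carbon gives a product that cannot enolise and reverts, so the ester settles on the CH2 side.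
- DDQ in 1,4-dioxane dehydrogenates F10 to 14.

Risk C, the final ether cleavage (step 11). The crowded C5 methoxy group sits next to the freed C6 oxygen and could be lost as well. The fallback sets out from 6 and comes back at 18. It changes the protecting-group plan so that the end game is neutral hydrogenolysis.
- AlCl3 in CH2Cl2 (0 °C to rt) removes the isopropyl group at the simple benzaldehyde stage and gives 2-bromovanillin F11.
- BnBr and K2CO3 in DMF give the benzyl ether F12.
- Steps 6 to 10 are then repeated with benzyl bromide in place of 2-bromopropane. This gives in turn the benzyl-series Knoevenagel adduct F13, its cyclised keto tautomer F14 (not isolated), the benzyl-series naphthol ester F15, the bis(benzyl ether) ester F16, the bis(benzyl ether) alcohol F17 and the bis(benzyl ether) aldehyde F18.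
- H2 (1 atm) over Pd/C in EtOAc at rt, stopped after two equivalents of uptake, cleaves both benzyl ethers and gives 18.

**Further compounds**
F1 | step 3 | 4-formyl-2-methoxyphenyl acetate (vanillin acetate) | CC(=O)Oc1ccc(C=O)cc1OC
F2 | step 3 | 4-formyl-2-methoxy-3-nitrophenyl acetate | CC(=O)Oc1ccc(C=O)c([N+](=O)[O-])c1OC
F3 | step 3 | 4-hydroxy-3-methoxy-2-nitrobenzaldehyde (2-nitrovanillin) | O=Cc1ccc(O)c(OC)c1[N+](=O)[O-]
F4 | step 3 | 3-methoxy-2-nitro-4-(propan-2-yloxy)benzaldehyde | O=Cc1ccc(OC(C)C)c(OC)c1[N+](=O)[O-]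
F5 | step 3 | 2-amino-3-methoxy-4-(propan-2-yloxy)benzaldehyde | O=Cc1ccc(OC(C)C)c(OC)c1N
F6 | step 3 | 6-formyl-2-methoxy-3-(propan-2-yloxy)benzenediazonium bromide | O=Cc1ccc(OC(C)C)c(OC)c1[N+]#N.[Br-]
F7 | step 7 | methyl 2-{[2-bromo-3-methoxy-4-(propan-2-yloxy)phenyl]methyl}-4-(3,4-dimethoxyphenyl)-3-oxobutanoate (racemic) | COC(=O)C(Cc1ccc(OC(C)C)c(OC)c1Br)C(=O)Cc1ccc(OC)c(OC)c1
F8 | step 7 | 4-[2-bromo-3-methoxy-4-(propan-2-yloxy)phenyl]-1-(3,4-dimethoxyphenyl)butan-2-one | O=C(CCc1ccc(OC(C)C)c(OC)c1Br)Cc1ccc(OC)c(OC)c1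
F9 | step 7 | 1-(3,4-dimethoxyphenyl)-8-methoxy-7-(propan-2-yloxy)-3,4-dihydronaphthalen-2(1H)-one (racemic) | O=C1CCc2ccc(OC(C)C)c(OC)c2C1c1ccc(OC)c(OC)c1
F10 | step 7 | methyl 4-(3,4-dimethoxyphenyl)-5-methoxy-3-oxo-6-(propan-2-yloxy)-1,2,3,4-tetrahydronaphthalene-2-carboxylate (racemic, keto/enol and diastereomer mixture) | COC(=O)C1Cc2ccc(OC(C)C)c(OC)c2C(c2ccc(OC)c(OC)c2)C1=O
F11 | step 11 | 2-bromo-4-hydroxy-3-methoxybenzaldehyde (2-bromovanillin) | O=Cc1ccc(O)c(OC)c1Br
F12 | step 11 | 4-(benzyloxy)-2-bromo-3-methoxybenzaldehyde | O=Cc1ccc(OCc2ccccc2)c(OC)c1Br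
F13 | step 11 | methyl 2-{[4-(benzyloxy)-2-bromo-3-methoxyphenyl]methylidene}-4-(3,4-dimethoxyphenyl)-3-oxobutanoate (E/Z mixture) | COC(=O)C(=Cc1ccc(OCc2ccccc2)c(OC)c1Br)C(=O)Cc1ccc(OC)c(OC)c1
F14 | step 11 | methyl 6-(benzyloxy)-4-(3,4-dimethoxyphenyl)-5-methoxy-3-oxo-3,4-dihydronaphthalene-2-carboxylate (racemic, not isolated) | COC(=O)C1=Cc2ccc(OCc3ccccc3)c(OC)c2C(c2ccc(OC)c(OC)c2)C1=O
F15 | step 11 | methyl 6-(benzyloxy)-4-(3,4-dimethoxyphenyl)-3-hydroxy-5-methoxynaphthalene-2-carboxylate | COC(=O)c1cc2ccc(OCc3ccccc3)c(OC)c2c(-c2ccc(OC)c(OC)c2)c1O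
F16 | step 11 | methyl 3,6-bis(benzyloxy)-4-(3,4-dimethoxyphenyl)-5-methoxynaphthalene-2-carboxylate | COC(=O)c1cc2ccc(OCc3ccccc3)c(OC)c2c(-c2ccc(OC)c(OC)c2)c1OCc1ccccc1
F17 | step 11 | [3,6-bis(benzyloxy)-4-(3,4-dimethoxyphenyl)-5-methoxynaphthalen-2-yl]methanol | OCc1cc2ccc(OCc3ccccc3)c(OC)c2c(-c2ccc(OC)c(OC)c2)c1OCc1ccccc1
F18 | step 11 | 3,6-bis(benzyloxy)-4-(3,4-dimethoxyphenyl)-5-methoxynaphthalene-2-carbaldehyde | O=Cc1cc2ccc(OCc3ccccc3)c(OC)c2c(-c2ccc(OC)c(OC)c2)c1OCc1ccccc1
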